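**Plan**
1. Cuts: the C8 ester comes off first. C2=C3 and C12=O are then taken back to C2H2–C3H and a C12 lactol. O–C10 and C9–C10 are cut together. The eight-membered ring that remains (O, C3–C9) is cut at C4=C5, O–C9 and C7–C8.
2. Enabling feature: in the furanone ring, C10 carries the ring oxygen and is α to the C1 ketone. Its neighbour C9 in the nine-membered ring (O, C3–C10) bears OH. C9 can therefore start as a silyl-acetal carbon on that same oxygen, and C10 as a carbenoid carbon that slips between O and C9.
3. Forward: butenolide (metathesis) → α-methylene lactone with C7–C8 (Barbier) → ester with the C1–C4 piece → eight-membered lactone, whose size forces the 4Z olefin → reductive silylation → diazoketone. The key step then closes the oxolanone ring and the ten-membered carbocycle and widens eight to nine. Dehydrogenation, desilylation, lactol oxidation and acylation follow.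
4. Stereochemistry: C6 and a temporary C3 centre come from two Sharpless kinetic resolutions. C7 forms anti to the C6 substituent. C8 comes from a chelated chair in the Barbier step. C9 comes from hydride delivery to the open face of the eight-membered lactone. C10 is relayed from C3, which is then erased as C2=C3.
5. Helpers: a nitrile as latent C1 acid, a C12 lactol silyl acetal as a diazoalkane-proof mask of the methylene lactone, and C3–H. All are removed in steps 11–17.

Key step: step 14

Remark: germacranolide numbering is used (C1–C10 carbocycle, C11–C13 lactone part, C14 on C10, C15 on C4). C12 of the lactol derivatives 18–28 is assumed to form as an inconsequential epimer mixture and is left undefined in their SMILES, because step 17 returns it to C=O.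

Step 1
Reactants: 1 (E)-crotonaldehyde; 2 vinylmagnesium bromide
Product: 3 rac-(E)-hexa-1,4-dien-3-ol
Conditions: THF, −78 to 0 °C; aq. NH4Cl
Reagents that add atoms: none
Why: Grignard 1,2-addition to the enal gives the racemic bis-allylic alcohol; no stereocentre is controlled here.

Step 2
Reactants: 3 rac-(E)-hexa-1,4-dien-3-ol
Product: 4 (3S,4E)-hexa-1,4-dien-3-ol (recovered alcohol)
Conditions: Ti(OiPr)4 (10 mol %), D-(−)-diisopropyl tartrate (12 mol %), t-BuOOH (0.6 equiv), 4 Å MS, CH2Cl2, −20 °C, run slightly beyond half conversion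
Reagents that add atoms: none
Why: Sharpless kinetic resolution; with the D-tartrate the (R)-alcohol is epoxidised fast at its more substituted propenyl bond, so the slow (S)-alcohol, which carries the future C6 centre, should remain in high enantiomeric purity.

Step 3
Reactants: 4 (3S,4E)-hexa-1,4-dien-3-ol; 5 2-(bromomethyl)acrylic acid
Product: 6 (3S,4E)-hexa-1,4-dien-3-yl 2-(bromomethyl)acrylate
Conditions: DCC, DMAP (5 mol %), CH2Cl2, 0 °C
Reagents that add atoms: none
Why: Steglich esterification acylates the carbinol oxygen without touching the C–O bond, so C6 is retained.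

Step 4
Reactants: 6 (3S,4E)-hexa-1,4-dien-3-yl 2-(bromomethyl)acrylate
Product: 7 (5R)-3-(bromomethyl)-5-[(E)-prop-1-enyl]furan-2(5H)-one
Conditions: second-generation Grubbs catalyst (3 mol %), CH2Cl2, reflux, 10 mM
Reagents that add atoms: none
Why: Ring-closing metathesis; the catalyst loads on the monosubstituted vinyl group and closes the five-membered ring on the acrylate olefin faster than it engages the disubstituted propenyl group, and C6 is untouched.

Step 5
Reactants: 7 (5R)-3-(bromomethyl)-5-[(E)-prop-1-enyl]furan-2(5H)-one; 8 glyoxylic acid (commercial monohydrate)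
Product: 9 (2S)-2-hydroxy-2-{(2R,3R)-4-methylidene-5-oxo-2-[(E)-prop-1-enyl]oxolan-3-yl}acetic acid (trans lactone; C6 C7 C8 as in 36)
Conditions: indium powder, THF/H2O (1:1), rt
Reagents that add atoms: none
Why: Indium Barbier allylation at the γ-carbon C7 creates the exocyclic methylene; C7 forms anti to the C6 propenyl group (trans lactone), and glyoxylic acid held on indium by carboxylate and aldehyde oxygen sits axial in the Zimmerman–Traxler chair, which should turn the ring-locked E-allyl unit to the C7/C8 syn adduct that is needed.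

Step 6
Reactants: 9 hydroxy acid
Product: 11 C8 O-TBS acid, via bis-silylated acid 10 (not isolated)
Conditions: TBSOTf (2.3 equiv), 2,6-lutidine, CH2Cl2, 0 °C; then AcOH/THF/H2O, rt
Reagents that add atoms: tert-butyldimethylsilyl triflate, CC(C)(C)[Si](C)(C)OS(=O)(=O)C(F)(F)F
Why: Silylation with a non-nucleophilic base spares the methylene lactone, and the labile silyl ester alone is hydrolysed by aqueous acetic acid.

Step 7
Reactants: 12 methacrolein; 13 acetonitrile
Product: 14 rac-3-hydroxy-4-methylpent-4-enenitrile
Conditions: n-BuLi, 13, THF, −78 °C; then 12; aq. NH4Cl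
Reagents that add atoms: none
Why: Aldol-type 1,2-addition of lithioacetonitrile to the enal gives the racemic β-hydroxy nitrile (C1–C4 and C15).

Step 8
Reactants: 14 rac-3-hydroxy-4-methylpent-4-enenitrile
Product: 15 (3R)-3-hydroxy-4-methylpent-4-enenitrile (recovered alcohol)
Conditions: Ti(OiPr)4 (10 mol %), L-(+)-diisopropyl tartrate (12 mol %), t-BuOOH (0.6 equiv), 4 Å MS, CH2Cl2, −20 °C
Reagents that add atoms: none
Why: Sharpless kinetic resolution of a 2-substituted allylic alcohol; the L-tartrate consumes the (S)-alcohol and leaves the (R)-alcohol, whose carbinol carbon is the temporary C3 centre.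

Step 9
Reactants: 11 C8 O-TBS acid; 15 (3R)-3-hydroxy-4-methylpent-4-enenitrile
Product: 16 ester of 11 with 15 (O–C9 bond made)
Conditions: DCC, DMAP (10 mol %), CH2Cl2, 0 °C to rt
Reagents that add atoms: none
Why: Steglich esterification joins the two halves at O–C9 with retention at C3 and C8.

Step 10
Reactants: 16 ester of 11 with 15
Product: 17 eight-membered (4Z)-lactone fused to the methylene lactone with a cyanomethyl group on C3
Conditions: second-generation Hoveyda–Grubbs catalyst (10 mol %), toluene, 80 °C, 1 mM, argon sparge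
Reagents that add atoms: none
Why: Ring-closing metathesis; the catalyst enters at the propenyl group and closes onto the 1,1-disubstituted olefin, the trans-fused lactone and three ring substituents gear the chain, the electron-poor methylene lactone stays out, and an eight-membered ring can hold only the cis (4Z) double bond.

Step 11
Reactants: 17 eight-membered lactone
Product: 20 eight-membered O-silyl lactol with a C12 O-silyl lactol and a C1 aldehyde, via tris-aluminium adduct 18 (not isolated), via silylated iminoalane 19 (not isolated)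
Conditions: i-Bu2AlH (3.3 equiv), CH2Cl2, −78 °C; 2,6-lutidine, TBSOTf (2.5 equiv), −78 to −30 °C; aq. potassium sodium tartrate, 0 °C
Reagents that add atoms: tert-butyldimethylsilyl triflate, CC(C)(C)[Si](C)(C)OS(=O)(=O)C(F)(F)F; water, O
Why: Reductive silylation of lactones together with nitrile-to-aldehyde reduction; the aluminium hemiacetals are trapped before they can open, and hydride should reach C9 from the ring face opposite to the C3 side chain, the C8 silyloxy group and C11 and anti to the C8–O bond (Felkin–Anh), which sets C9.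

Step 12
Reactants: 20 aldehyde
Product: 21 C1 carboxylic acid
Conditions: NaClO2, NaH2PO4, 2-methyl-2-butene, t-BuOH/H2O, 0 °C
Reagents that add atoms: sodium chlorite, [Na+].[O-]Cl=O
Why: Pinnick oxidation works in a buffered medium that the silyl acetals and olefins should tolerate, the scavenger taking up the hypochlorous acid.

Step 13
Reactants: 21 C1 carboxylic acid
Product: 23 2-diazo-3-ketone (C10 diazo carbon bearing C14), via mixed carbonic anhydride 22 (not isolated)
Conditions: i-BuOCOCl, Et3N, Et2O, −20 °C; then CH3CHN2 in Et2O (distilled from N-ethyl-N-nitrosourea/aq. KOH), 0 °C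
Reagents that add atoms: diazoethane, CC=[N+]=[N-]
Why: Acylation of a diazoalkane by a mixed anhydride (first stage of the Arndt–Eistert sequence); the masked methylene lactone is now an unactivated olefin and should not undergo dipolar cycloaddition.

Step 14
Reactants: 23 2-diazo-3-ketone
Product: 25 ether-bridged oxolan-3-one with nine-membered oxacycle and ten-membered carbocycle (C4 and C9 cis on the oxolane ring), via bicyclic oxonium ylide 24 (not isolated)
Conditions: Cu(CF3COCHCOCF3)2 (10 mol %), CH2Cl2, reflux, slow addition of 23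
Reagents that add atoms: none
Why: Proposed new method: loss of N2 gives an electrophilic copper carbenoid at C10 that is captured by the 1,5-related acetal oxygen on C3 (five-membered ring closed by O-attack on the carbenoid carbon) to give ylide 24, whose O–C9 bond, weakened by the C9 silyloxy group, breaks to a radical pair or a silyloxycarbenium/enolate pair that recombines at C10, a Stevens [1,2]-shift. C10 is thereby inserted into the O–C9 bond, so the eight-membered ring (O, C3–C9) becomes the nine-membered ring (O, C3–C10) by one-atom ring expansion, and the ten-membered carbocycle is closed at C9–C10 in the same event. The closest known reaction type is the copper- or rhodium-catalysed oxonium ylide/[1,2]-shift of five- and six-membered cyclic mixed acetals with a tethered diazoketone, which gives ether-bridged seven- and eight-membered carbocycles; new here are the eight-membered O-silyl lactol and the methyl group on the diazo carbon. C10 is set by C3, because the six-atom bridge C4–C9 can span only one face of the new oxolanone, so C9 is delivered to C10 cis to C4. C9 keeps the configuration fixed in step 11 (suprafacial shift with retention), and if the pair separates, Felkin–Anh attack of the enolate anti to the C8 silyloxy group leads to the same epimer. The step needs O-attack to outrun 1,2-hydride shift from C14, cyclopropanation of C4=C5 and insertion into C9–H; the strongly electrophilic hexafluoroacetylacetonate carbenoid, the short 1,5-distance to oxygen, and the fact that cyclopropanation would have to join two fully substituted carbons (C10 and C4) should secure this.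

Step 15
Reactants: 25 ether-bridged oxolan-3-one
Product: 27 3(2H)-furanone tris-silyl ether, via trimethylsilyl enol ether 26 (not isolated)
Conditions: LiN(SiMe3)2, Me3SiCl (internal quench), THF, −78 °C; then Pd(OAc)2 (1.1 equiv), MeCN, rt
Reagents that add atoms: none
Why: Saegusa–Ito oxidation; C10 is quaternary so only C2 can be enolised, the internal quench limits β-elimination of the ring oxygen, and loss of the outward C3–H removes the temporary C3 centre.

Step 16
Reactants: 27 furanone tris-silyl ether
Product: 28 C12 lactol 8,9-diol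
Conditions: HF·pyridine, pyridine/THF, 0 °C to rt
Reagents that add atoms: none
Why: Buffered fluoride desilylation removes the lactol silyl group and both silyl ethers without base, so the β-hydroxy ketone unit C9–C10–C1 is not exposed to retro-aldol conditions.

Step 17
Reactants: 28 C12 lactol 8,9-diol
Product: 29 8,9-diol α-methylene lactone (deacyl 36)
Conditions: PhI(OAc)2 (1.1 equiv), TEMPO (10 mol %), CH2Cl2, rt
Reagents that add atoms: none
Why: Oxoammonium oxidation takes lactols much faster than hindered secondary alcohols and restores the α-methylene-γ-butyrolactone.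

Step 18
Reactants: 30 acetaldehyde; 31 tert-butyl acrylate
Product: 32 rac-tert-butyl 3-hydroxy-2-methylidenebutanoate
Conditions: DABCO (0.5 equiv), dioxane/H2O, rt
Reagents that add atoms: none
Why: Morita–Baylis–Hillman reaction; the carbinol centre is lost in the next step.

Step 19
Reactants: 32 rac-tert-butyl 3-hydroxy-2-methylidenebutanoate
Product: 34 tert-butyl (E)-2-(acetoxymethyl)but-2-enoate, via secondary allylic acetate 33 (not isolated)
Conditions: Ac2O, Et3N, DMAP (cat.), CH2Cl2, 0 °C; then DABCO (20 mol %), THF, reflux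
Reagents that add atoms: acetic anhydride, CC(=O)OC(C)=O
Why: Acetylation followed by amine-catalysed allylic transposition (two SN2′ steps) leads to the more stable primary acetate with the methyl group trans to the ester (E).

Step 20
Reactants: 34 tert-butyl (E)-2-(acetoxymethyl)but-2-enoate
Product: 35 (E)-2-(acetoxymethyl)but-2-enoic acid
Conditions: CF3CO2H/CH2Cl2 (1:4), 0 °C to rt
Reagents that add atoms: none
Why: Acidolysis of the tert-butyl ester leaves the acetate and the olefin geometry untouched.

Step 21
Reactants: 29 8,9-diol α-methylene lactone; 35 (E)-2-(acetoxymethyl)but-2-enoic acid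
Product: 36 CNP0231561.1 (6R,7S,8S,9S,10R)
Conditions: 35 (1.05 equiv), DCC, DMAP (10 mol %), CH2Cl2, −20 to 0 °C
Reagents that add atoms: none
Why: Steglich esterification; the C9 hydroxyl is neopentyl-like (next to quaternary C10), so the C8 hydroxyl should be acylated first.

**Compound list**
1 | (E)-crotonaldehyde | C/C=C/C=O | starting material
2 | vinylmagnesium bromide | C=C[Mg]Br | starting material
3 | rac-(E)-hexa-1,4-dien-3-ol | C=CC(O)/C=C/C | intermediate
4 | (3S,4E)-hexa-1,4-dien-3-ol | C=C[C@H](O)/C=C/C | intermediate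
5 | 2-(bromomethyl)acrylic acid | C=C(CBr)C(=O)O | starting material
6 | (3S,4E)-hexa-1,4-dien-3-yl 2-(bromomethyl)acrylate | C=C[C@H](OC(=O)C(=C)CBr)/C=C/C | intermediate
7 | (5R)-3-(bromomethyl)-5-[(E)-prop-1-enyl]furan-2(5H)-one | O=C1O[C@H](/C=C/C)C=C1CBr | intermediate
8 | glyoxylic acid | O=CC(=O)O | starting material
9 | Barbier adduct, C8 hydroxy acid | C=C1C(=O)O[C@H](/C=C/C)[C@H]1[C@H](O)C(=O)O | intermediate
10 | bis-silylated acid (silyl ether and silyl ester) | C=C1C(=O)O[C@H](/C=C/C)[C@H]1[C@H](O[Si](C)(C)C(C)(C)C)C(=O)O[Si](C)(C)C(C)(C)C | intermediate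
11 | C8 O-TBS acid | C=C1C(=O)O[C@H](/C=C/C)[C@H]1[C@H](O[Si](C)(C)C(C)(C)C)C(=O)O | intermediate
12 | methacrolein | C=C(C)C=O | starting material
13 | acetonitrile | CC#N | starting material
14 | rac-3-hydroxy-4-methylpent-4-enenitrile | C=C(C)C(O)CC#N | intermediate
15 | (3R)-3-hydroxy-4-methylpent-4-enenitrile | C=C(C)[C@H](O)CC#N | intermediate
16 | ester of 11 with 15 | C=C1C(=O)O[C@H](/C=C/C)[C@H]1[C@H](O[Si](C)(C)C(C)(C)C)C(=O)O[C@H](CC#N)C(C)=C | intermediate
17 | eight-membered (4Z)-lactone | C=C1C(=O)O[C@@H]2/C=C(/C)[C@@H](CC#N)OC(=O)[C@@H](O[Si](C)(C)C(C)(C)C)[C@@H]12 | intermediate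
18 | tris-aluminium adduct | C=C1C(O[Al](CC(C)C)CC(C)C)O[C@@H]2/C=C(/C)[C@@H](CC=N[Al](CC(C)C)CC(C)C)O[C@@H](O[Al](CC(C)C)CC(C)C)[C@@H](O[Si](C)(C)C(C)(C)C)[C@@H]12 | intermediate
19 | silylated iminoalane | C=C1C(O[Si](C)(C)C(C)(C)C)O[C@@H]2/C=C(/C)[C@@H](CC=N[Al](CC(C)C)CC(C)C)O[C@@H](O[Si](C)(C)C(C)(C)C)[C@@H](O[Si](C)(C)C(C)(C)C)[C@@H]12 | intermediate
20 | eight-membered O-silyl lactol, C1 aldehyde | C=C1C(O[Si](C)(C)C(C)(C)C)O[C@@H]2/C=C(/C)[C@@H](CC=O)O[C@@H](O[Si](C)(C)C(C)(C)C)[C@@H](O[Si](C)(C)C(C)(C)C)[C@@H]12 | intermediate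
21 | C1 carboxylic acid | C=C1C(O[Si](C)(C)C(C)(C)C)O[C@@H]2/C=C(/C)[C@@H](CC(=O)O)O[C@@H](O[Si](C)(C)C(C)(C)C)[C@@H](O[Si](C)(C)C(C)(C)C)[C@@H]12 | intermediate
22 | mixed carbonic anhydride | C=C1C(O[Si](C)(C)C(C)(C)C)O[C@@H]2/C=C(/C)[C@@H](CC(=O)OC(=O)OCC(C)C)O[C@@H](O[Si](C)(C)C(C)(C)C)[C@@H](O[Si](C)(C)C(C)(C)C)[C@@H]12 | intermediate
23 | 2-diazo-3-ketone | C=C1C(O[Si](C)(C)C(C)(C)C)O[C@@H]2/C=C(/C)[C@@H](CC(=O)C(C)=[N+]=[N-])O[C@@H](O[Si](C)(C)C(C)(C)C)[C@@H](O[Si](C)(C)C(C)(C)C)[C@@H]12 | intermediate
24 | bicyclic oxonium ylide | C=C1C(O[Si](C)(C)C(C)(C)C)O[C@@H]2/C=C(/C)[C@H]3CC(=O)[C-](C)[O+]3[C@@H](O[Si](C)(C)C(C)(C)C)[C@@H](O[Si](C)(C)C(C)(C)C)[C@@H]12 | intermediate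
25 | ether-bridged oxolan-3-one | C=C1C(O[Si](C)(C)C(C)(C)C)O[C@@H]2/C=C(/C)[C@H]3CC(=O)[C@](C)(O3)[C@@H](O[Si](C)(C)C(C)(C)C)[C@@H](O[Si](C)(C)C(C)(C)C)[C@@H]12 | intermediate
26 | trimethylsilyl enol ether | C=C1C(O[Si](C)(C)C(C)(C)C)O[C@@H]2/C=C(/C)[C@H]3C=C(O[Si](C)(C)C)[C@](C)(O3)[C@@H](O[Si](C)(C)C(C)(C)C)[C@@H](O[Si](C)(C)C(C)(C)C)[C@@H]12 | intermediate
27 | 3(2H)-furanone tris-silyl ether | C=C1C(O[Si](C)(C)C(C)(C)C)O[C@@H]2/C=C(/C)C3=CC(=O)[C@](C)(O3)[C@@H](O[Si](C)(C)C(C)(C)C)[C@@H](O[Si](C)(C)C(C)(C)C)[C@@H]12 | intermediate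
28 | C12 lactol 8,9-diol | C=C1C(O)O[C@@H]2/C=C(/C)C3=CC(=O)[C@](C)(O3)[C@@H](O)[C@@H](O)[C@@H]12 | intermediate
29 | 8,9-diol α-methylene lactone | C=C1C(=O)O[C@@H]2/C=C(/C)C3=CC(=O)[C@](C)(O3)[C@@H](O)[C@@H](O)[C@@H]12 | intermediate
30 | acetaldehyde | CC=O | starting material
31 | tert-butyl acrylate | C=CC(=O)OC(C)(C)C | starting material
32 | rac-tert-butyl 3-hydroxy-2-methylidenebutanoate | CC(O)C(=C)C(=O)OC(C)(C)C | intermediate
33 | rac-tert-butyl 3-acetoxy-2-methylidenebutanoate | CC(OC(C)=O)C(=C)C(=O)OC(C)(C)C | intermediate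
34 | tert-butyl (E)-2-(acetoxymethyl)but-2-enoate | CC(C)(C)OC(=O)/C(=C/C)COC(C)=O | intermediate
35 | (E)-2-(acetoxymethyl)but-2-enoic acid | OC(=O)/C(=C/C)COC(C)=O | intermediate
36 | CNP0231561.1 | C=C1C(=O)O[C@@H]2/C=C(/C)C3=CC(=O)[C@](C)(O3)[C@@H](O)[C@@H](OC(=O)/C(=C/C)COC(C)=O)[C@@H]12 | target

**Step count**
Total steps: 21. Longest linear sequence: 16 (steps 1–6, 9–17, 21).

**Steps most likely to fail**

1. Step 14.
   - What may go wrong: the carbenoid may be consumed by 1,2-hydride shift, by cyclopropanation of C4=C5 or by C–H insertion before the acetal oxygen attacks, or the ylide may revert instead of rearranging.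
   - Fallback (from 23, back at 25): no carbenoid is used, and the two bonds are made one after the other by ionic reactions of known type. HBF4·OEt2 (1 equiv, CH2Cl2, −78 °C) protonates the diazo carbon, and the acetal oxygen displaces N2; this is the acid-induced cyclisation of γ-alkoxy diazoketones to oxolan-3-ones. The acetal oxonium ion then collapses to the C9 aldehyde with loss of its silyl group, giving ring-opened keto aldehyde F1 (C10 epimers).
   - TBSOTf/Et3N converts the ketone into the more substituted, oxygen-stabilised silyl enol ether F2. A catalytic amount of TBSOTf (CH2Cl2, −78 °C, high dilution) then closes C9–C10 by an intramolecular silyl-transfer Mukaiyama aldol reaction. Attack should be Felkin–Anh at C9, on the enol ether face cis to C4, and gives 25.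

2. Step 5.
   - What may go wrong: simple diastereoselection at C8 may be poor or reversed if the carboxylate does not stay bound to indium and the ordinary chair operates.
   - Fallback (from 7, back at 16): the non-chelated outcome is accepted and C8 is set by SN2 inversion. The Barbier reaction then delivers C8-epimeric hydroxy acid F3. DCC/DMAP coupling with 15 (slow addition of the acid) gives hydroxy ester F4.
   - A Mitsunobu reaction with formic acid (PPh3, DIAD, THF, 0 °C) inverts the activated α-carbonyl carbinol to formate F5. NaHCO3 in MeOH removes the formyl group to give hydroxy ester F6. TBSOTf/2,6-lutidine then gives 16.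

3. Step 21.
   - What may go wrong: site selectivity between the two secondary hydroxyl groups may be poor, or the acyl group may migrate from O8 to O9.
   - Fallback (from 27, back at 36): steric differentiation is used in the deprotection instead of the acylation. Short treatment with pyridine-buffered HF·pyridine at 0 °C should remove the lactol silyl group and the less hindered C8 silyl ether but leave the neopentyl C9 silyl ether, giving C9-silyl lactol F7.
   - PhI(OAc)2/TEMPO gives C9-silyl hydroxy lactone F8. DCC/DMAP with 35 gives C9-silyl ester F9. HF·pyridine at rt then gives 36.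

**Further compounds**
F1 | step 14 | ring-opened keto aldehyde | C=C1C(O[Si](C)(C)C(C)(C)C)O[C@H](/C=C(/C)[C@H]2CC(=O)C(C)O2)[C@H]1[C@H](O[Si](C)(C)C(C)(C)C)C=O
F2 | step 14 | silyl enol ether | C=C1C(O[Si](C)(C)C(C)(C)C)O[C@H](/C=C(/C)[C@H]2CC(O[Si](C)(C)C(C)(C)C)=C(C)O2)[C@H]1[C@H](O[Si](C)(C)C(C)(C)C)C=O
F3 | step 5 | C8-epimeric hydroxy acid | C=C1C(=O)O[C@H](/C=C/C)[C@H]1[C@@H](O)C(=O)O
F4 | step 5 | hydroxy ester (C8 epimer) | C=C1C(=O)O[C@H](/C=C/C)[C@H]1[C@@H](O)C(=O)O[C@H](CC#N)C(C)=C
F5 | step 5 | formate (C8 inverted) | C=C1C(=O)O[C@H](/C=C/C)[C@H]1[C@H](OC=O)C(=O)O[C@H](CC#N)C(C)=C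
F6 | step 5 | hydroxy ester (C8 as in 36) | C=C1C(=O)O[C@H](/C=C/C)[C@H]1[C@H](O)C(=O)O[C@H](CC#N)C(C)=C
F7 | step 21 | C9-silyl lactol | C=C1C(O)O[C@@H]2/C=C(/C)C3=CC(=O)[C@](C)(O3)[C@@H](O[Si](C)(C)C(C)(C)C)[C@@H](O)[C@@H]12
F8 | step 21 | C9-silyl hydroxy lactone | C=C1C(=O)O[C@@H]2/C=C(/C)C3=CC(=O)[C@](C)(O3)[C@@H](O[Si](C)(C)C(C)(C)C)[C@@H](O)[C@@H]12
F9 | step 21 | C9-silyl ester | C=C1C(=O)O[C@@H]2/C=C(/C)C3=CC(=O)[C@](C)(O3)[C@@H](O[Si](C)(C)C(C)(C)C)[C@@H](OC(=O)/C(=C/C)COC(C)=O)[C@@H]12
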